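**Plan**

- Retrosynthesis: cut C11–OOH (singlet-oxygen ene), then C10=C11 (cross-metathesis), C8–C9 (allylation of a C8 aldehyde), the ester bond at O–C1 and the C3/C4 oxirane (directed epoxidation of a C2 allylic alcohol). The spiro-oxirane C7–O/C14–O is traced to a C7=C14 alkene, and C1–O and C8–O to (R)-carvone.
- Enabling feature: in the cyclohexenone precursor the oxygen on C1 is homoallylic to the C7=C14 alkene (O–C1–C6–C7=C14), so a carbonate on that oxygen can reach C7 through a six-membered ring.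
- Forward: carvone is oxygenated at C8 (chloride, acetate, silyl ether) and at C1 (Rubottom). The 1,3-dioxan-2-one ring is closed by iodocarbonate cyclisation and opened again to the C7/C14 oxirane. The C3/C4 oxirane follows, and C9–C13 are attached last.
- Stereochemistry: C6 comes from carvone; C1 is set trans to it by the Rubottom oxidation; C7 by tethered oxygen delivery from C1; C3/C4 by hydroxyl-directed epoxidation from a C2 carbinol set by Luche reduction; the E alkene by the ene reaction.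

Key step: step 7

Remark (numbering): C1–C15 denote the target skeleton in all intermediates: C1 acyloxy CH, C2 ring ketone, C3/C4 ring oxirane, C5 CH2, C6 CH, C7/C14 spiro-oxirane, C8 side-chain ketone, C9=C10, C11 hydroperoxy carbon, C12/C13 its methyls, C15 methyl on C3.
Remark (C8 carbinol): the C8 carbinol centre in 21, 22 and 24 is assumed to form as an epimer mixture; this is harmless because C8 becomes a ketone, and the SMILES leave it undefined.

**Route**

Step 1
Reactants: 1 (R)-carvone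
Product: 2 (5R)-5-(3-chloroprop-1-en-2-yl)-2-methylcyclohex-2-en-1-one
Conditions: Ca(OCl)2, CO2 (dry ice), CH2Cl2/H2O, 0 °C
Reagents that add atoms: calcium hypochlorite, [Ca+2].[O-]Cl.[O-]Cl
Why: Ene-type allylic chlorination by hypochlorous acid formed in situ attacks only the electron-rich isopropenyl alkene, and because the 2-substituted allyl unit is symmetrical the double-bond shift leaves constitution and the C6 stereocentre unchanged.

Step 2
Reactants: 2 (5R)-5-(3-chloroprop-1-en-2-yl)-2-methylcyclohex-2-en-1-one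
Product: 3 2-[(1R)-4-methyl-5-oxocyclohex-3-en-1-yl]prop-2-en-1-yl acetate
Conditions: KOAc, Bu4NI (cat.), DMF, 50 °C
Reagents that add atoms: potassium acetate, CC(=O)[O-].[K+]
Why: SN2 displacement of a primary allylic chloride by acetate under iodide (Finkelstein) catalysis; an SN2′ course would give the same product.

Step 3
Reactants: 3 2-[(1R)-4-methyl-5-oxocyclohex-3-en-1-yl]prop-2-en-1-yl acetate
Product: 4 (5R)-5-(3-hydroxyprop-1-en-2-yl)-2-methylcyclohex-2-en-1-one
Conditions: K2CO3 (cat.), MeOH, 0 °C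
Reagents that add atoms: none
Why: Base-catalysed transesterification of a primary acetate, mild enough to leave the enone untouched.

Step 4
Reactants: 4 (5R)-5-(3-hydroxyprop-1-en-2-yl)-2-methylcyclohex-2-en-1-one; 5 tert-butyl(chloro)diphenylsilane
Product: 6 (5R)-5-(3-{[tert-butyl(diphenyl)silyl]oxy}prop-1-en-2-yl)-2-methylcyclohex-2-en-1-one
Conditions: imidazole, DMF, 0 °C to rt
Reagents that add atoms: tert-butyl(chloro)diphenylsilane (5), CC(C)(C)[Si](Cl)(c1ccccc1)c1ccccc1
Why: Imidazole-promoted silylation of a primary alcohol; this silyl ether is chosen because it must outlast LDA, peracid, IBr, carbonate/methanol and borohydride.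

Step 5
Reactants: 6 (5R)-5-(3-{[tert-butyl(diphenyl)silyl]oxy}prop-1-en-2-yl)-2-methylcyclohex-2-en-1-one
Product: 9 (5S,6S)-5-(3-{[tert-butyl(diphenyl)silyl]oxy}prop-1-en-2-yl)-6-hydroxy-2-methylcyclohex-2-en-1-one (OH trans to the side chain), via trimethylsilyl dienol ether 7 (not isolated), via α-trimethylsilyloxy ketone 8 (not isolated)
Conditions: LDA, THF, −78 °C, then TMSCl; solvent change to CH2Cl2; mCPBA, NaHCO3, −20 °C; citric acid, MeOH, rt
Reagents that add atoms: mCPBA, OOC(=O)c1cccc(Cl)c1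
Why: Rubottom oxidation: kinetic α′-deprotonation gives the cross-conjugated silyl dienol ether, whose C1=C2 bond is epoxidised on the face opposite the adjacent C6 substituent (far faster than the allylic-ether alkene), and silyl migration followed by mild methanolysis gives the trans α′-hydroxy enone, setting C1.

Step 6
Reactants: 9 (5S,6S)-5-(3-{[tert-butyl(diphenyl)silyl]oxy}prop-1-en-2-yl)-6-hydroxy-2-methylcyclohex-2-en-1-one; 10 di-tert-butyl dicarbonate
Product: 11 tert-butyl (1S,6S)-6-(3-{[tert-butyl(diphenyl)silyl]oxy}prop-1-en-2-yl)-3-methyl-2-oxocyclohex-3-en-1-yl carbonate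
Conditions: Boc2O, DMAP (cat.), MeCN, rt
Reagents that add atoms: di-tert-butyl dicarbonate (10), CC(C)(C)OC(=O)OC(=O)OC(C)(C)C
Why: DMAP-catalysed O-acylation of the secondary alcohol (carbonate formation) installs the internal oxygen nucleophile without touching a stereocentre.

Step 7
Reactants: 11 tert-butyl (1S,6S)-6-(3-{[tert-butyl(diphenyl)silyl]oxy}prop-1-en-2-yl)-3-methyl-2-oxocyclohex-3-en-1-yl carbonate
Product: 12 (4S,4aR,8aS)-4-({[tert-butyl(diphenyl)silyl]oxy}methyl)-4-(iodomethyl)-7-methyl-4a,5-dihydro-4H-1,3-benzodioxine-2,8(8aH)-dione (trans-fused iodomethyl cyclic carbonate)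
Conditions: IBr (1.3 equiv), PhMe/CH2Cl2, −85 °C; aq. Na2S2O3/NaHCO3 quench
Reagents that add atoms: iodine monobromide, IBr
Why: IBr transfers I+ to the electron-rich 1,1-disubstituted C7=C14 alkene (the enone alkene is too electron-poor to compete), the carbonyl oxygen of the carbonate on O–C1 opens the iodonium ion at the more substituted carbon C7 anti to iodine, and the resulting dioxacarbenium ion loses its tert-butyl group to bromide, so C7–O and C14–I form irreversibly. The closest known reaction type is the iodocarbonate cyclisation of homoallylic tert-butyl carbonates in its low-temperature IBr form, which is established for 1,1-disubstituted alkenes that give tertiary C–O centres. The 1,3-dioxan-2-one ring closes in the 6-exo-trig mode (7-endo attack at C14 is anti-Markovnikov and not expected) and is trans-fused to the cyclohexenone because O–C1 and C6–C7 are trans-diequatorial. The new stereocentre C7 is controlled by the tether from C1 together with the C6–C7 rotamer: with C6–H close to the plane of the C7=C14 bond, the CH2–I+ terminus takes the equatorial site of the chair-like transition state and the CH2OSi arm the axial one, whereas the other rotamer would push the iodonium-bearing methylene into the axial site between C1–H and C5H2. Oxygen therefore reaches the alkene face turned towards C1, which corresponds to the C7 configuration of the target once the oxirane is closed in step 8. The step needs alkene site selectivity (secured by electronics), Markovnikov regioselectivity (secured by the tertiary C7) and facial selectivity (secured by tether and rotamer preference, to be checked on 12 by NOE or X-ray analysis).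

Step 8
Reactants: 12 trans-fused iodomethyl cyclic carbonate
Product: 13 (5R,6S)-5-[(2R)-2-({[tert-butyl(diphenyl)silyl]oxy}methyl)oxiran-2-yl]-6-hydroxy-2-methylcyclohex-2-en-1-one
Conditions: K2CO3, MeOH (degassed), 0 °C
Reagents that add atoms: none
Why: Carbonate methanolysis releases the tertiary C7 alkoxide, which closes the oxirane by intramolecular Williamson (3-exo-tet) displacement of iodide at C14, so the C7–O bond and the C7 configuration are retained while O–C1 is freed.

Step 9
Reactants: 13 (5R,6S)-5-[(2R)-2-({[tert-butyl(diphenyl)silyl]oxy}methyl)oxiran-2-yl]-6-hydroxy-2-methylcyclohex-2-en-1-one; 14 3-methylbutanoyl chloride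
Product: 15 (1S,6R)-6-[(2R)-2-({[tert-butyl(diphenyl)silyl]oxy}methyl)oxiran-2-yl]-3-methyl-2-oxocyclohex-3-en-1-yl 3-methylbutanoate
Conditions: pyridine, DMAP (cat.), CH2Cl2, 0 °C
Reagents that add atoms: 3-methylbutanoyl chloride (14), CC(C)CC(=O)Cl
Why: DMAP-catalysed esterification of the secondary α-ketol with an acid chloride under weakly basic conditions that should not epimerise C1.

Step 10
Reactants: 15 (1S,6R)-6-[(2R)-2-({[tert-butyl(diphenyl)silyl]oxy}methyl)oxiran-2-yl]-3-methyl-2-oxocyclohex-3-en-1-yl 3-methylbutanoate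
Product: 16 (1S,2S,6R)-6-[(2R)-2-({[tert-butyl(diphenyl)silyl]oxy}methyl)oxiran-2-yl]-2-hydroxy-3-methylcyclohex-3-en-1-yl 3-methylbutanoate
Conditions: NaBH4, CeCl3·7H2O, MeOH, −78 °C
Reagents that add atoms: none
Why: Luche 1,2-reduction: with the C1 and C6 substituents equatorial, axial hydride delivery to C2 (opposite the axial C1–H) should give the equatorial carbinol, trans to the C1 ester and cis to the C6 side chain, while cerium suppresses conjugate reduction and the low temperature suppresses acyl migration.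

Step 11
Reactants: 16 (1S,2S,6R)-6-[(2R)-2-({[tert-butyl(diphenyl)silyl]oxy}methyl)oxiran-2-yl]-2-hydroxy-3-methylcyclohex-3-en-1-yl 3-methylbutanoate
Product: 17 (1R,2R,3S,4R,6S)-4-[(2R)-2-({[tert-butyl(diphenyl)silyl]oxy}methyl)oxiran-2-yl]-2-hydroxy-1-methyl-7-oxabicyclo[4.1.0]heptan-3-yl 3-methylbutanoate
Conditions: mCPBA, NaHCO3, CH2Cl2, 0 °C
Reagents that add atoms: mCPBA, OOC(=O)c1cccc(Cl)c1
Why: Henbest (hydroxyl-directed) peracid epoxidation: hydrogen bonding of the pseudo-equatorial allylic C2–OH to the peracid delivers oxygen to the C3=C4 face syn to that hydroxyl, which is the face of the C6 side chain, setting C3 and C4.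

Step 12
Reactants: 17 ring-epoxy alcohol silyl ether
Product: 18 (1R,2R,3S,4R,6S)-2-hydroxy-4-[(2S)-2-(hydroxymethyl)oxiran-2-yl]-1-methyl-7-oxabicyclo[4.1.0]heptan-3-yl 3-methylbutanoate
Conditions: TBAF, AcOH (1:1), THF, 0 °C to rt
Reagents that add atoms: none
Why: Fluoride-induced cleavage of the silyl ether (strong Si–F bond), buffered with acetic acid so that no free alkoxide can trigger acyl migration or a Payne-type oxirane migration.

Step 13
Reactants: 18 diol
Product: 19 (1S,3S,4R,6S)-4-[(2R)-2-formyloxiran-2-yl]-1-methyl-2-oxo-7-oxabicyclo[4.1.0]heptan-3-yl 3-methylbutanoate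
Conditions: Dess–Martin periodinane (3 equiv), NaHCO3, CH2Cl2, 0 °C to rt
Reagents that add atoms: none
Why: Dess–Martin oxidation of the secondary C2 carbinol and the primary C8 alcohol in one operation; buffered, non-enolising conditions preserve C1, and the aldehyde has no α-hydrogen.

Step 14
Reactants: 19 keto aldehyde; 20 2-allyl-4,4,5,5-tetramethyl-1,3,2-dioxaborolane
Product: 22 (1S,3S,4R,6S)-4-[(2R)-2-(1-hydroxybut-3-en-1-yl)oxiran-2-yl]-1-methyl-2-oxo-7-oxabicyclo[4.1.0]heptan-3-yl 3-methylbutanoate, via pinacol borate ester 21 (not isolated)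
Conditions: allyl-B(pin), CH2Cl2, rt; aq. NaHCO3 work-up
Reagents that add atoms: 2-allyl-4,4,5,5-tetramethyl-1,3,2-dioxaborolane (20), C=CCB1OC(C)(C)C(C)(C)O1
Why: Uncatalysed allylboration through a closed six-membered (Zimmerman–Traxler) transition state, which discriminates the aldehyde from the hindered ring ketone, the ester and both oxiranes; the new C8 carbinol centre is inconsequential because it is oxidised in step 16.

Step 15
Reactants: 22 homoallylic alcohol; 23 2-methylbut-2-ene
Product: 24 (1S,3S,4R,6S)-4-[(2R)-2-(1-hydroxy-4-methylpent-3-en-1-yl)oxiran-2-yl]-1-methyl-2-oxo-7-oxabicyclo[4.1.0]heptan-3-yl 3-methylbutanoate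
Conditions: Grubbs II (5 mol %), 2-methylbut-2-ene (excess)/CH2Cl2, rt
Reagents that add atoms: 2-methylbut-2-ene (23), CC=C(C)C
Why: Olefin cross-metathesis with excess 2-methylbut-2-ene converts the allyl group into the prenyl group, tolerates free hydroxyl, ketone, ester and epoxide functions, and is driven by loss of propene.

Step 16
Reactants: 24 prenyl carbinol
Product: 25 (1S,3S,4R,6S)-1-methyl-4-[(2R)-2-(4-methylpent-3-enoyl)oxiran-2-yl]-2-oxo-7-oxabicyclo[4.1.0]heptan-3-yl 3-methylbutanoate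
Conditions: Dess–Martin periodinane, NaHCO3, CH2Cl2, 0 °C; used crude
Reagents that add atoms: none
Why: Dess–Martin oxidation of a homoallylic alcohol under buffered conditions gives the β,γ-unsaturated ketone without migration of the C10=C11 bond, provided the product is not exposed to acidic or basic media.

Step 17
Reactants: 25 β,γ-unsaturated ketone
Product: 26 (1S,3S,4R,6S)-4-{(2R)-2-[(2E)-4-hydroperoxy-4-methylpent-2-enoyl]oxiran-2-yl}-1-methyl-2-oxo-7-oxabicyclo[4.1.0]heptan-3-yl 3-methylbutanoate (CNP0131119.1)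
Conditions: O2, tetraphenylporphyrin (cat.), visible light, CH2Cl2, −20 °C
Reagents that add atoms: dioxygen, O=O
Why: Schenck ene reaction of singlet oxygen: oxygen adds to C11 with transfer of a C9 hydrogen, the site favoured because the new C9=C10 bond forms in conjugation with the C8 carbonyl, giving the (E)-γ-hydroperoxy enone; no stereocentre is created and no other alkene is present.

**Compound list**

1 | (R)-carvone | CC1=CC[C@H](CC1=O)C(=C)C | starting material
2 | (5R)-5-(3-chloroprop-1-en-2-yl)-2-methylcyclohex-2-en-1-one | CC1=CC[C@H](CC1=O)C(=C)CCl | intermediate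
3 | 2-[(1R)-4-methyl-5-oxocyclohex-3-en-1-yl]prop-2-en-1-yl acetate | CC1=CC[C@H](CC1=O)C(=C)COC(C)=O | intermediate
4 | (5R)-5-(3-hydroxyprop-1-en-2-yl)-2-methylcyclohex-2-en-1-one | CC1=CC[C@H](CC1=O)C(=C)CO | intermediate
5 | tert-butyl(chloro)diphenylsilane | CC(C)(C)[Si](Cl)(c1ccccc1)c1ccccc1 | starting material
6 | (5R)-5-(3-{[tert-butyl(diphenyl)silyl]oxy}prop-1-en-2-yl)-2-methylcyclohex-2-en-1-one | CC1=CC[C@H](CC1=O)C(=C)CO[Si](c1ccccc1)(c1ccccc1)C(C)(C)C | intermediate
7 | tert-butyl({2-[(1R)-4-methyl-3-[(trimethylsilyl)oxy]cyclohexa-2,4-dien-1-yl]prop-2-en-1-yl}oxy)diphenylsilane | C[Si](C)(C)OC1=C[C@@H](CC=C1C)C(=C)CO[Si](c1ccccc1)(c1ccccc1)C(C)(C)C | intermediate (not isolated)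
8 | (5S,6S)-5-(3-{[tert-butyl(diphenyl)silyl]oxy}prop-1-en-2-yl)-2-methyl-6-[(trimethylsilyl)oxy]cyclohex-2-en-1-one | C[Si](C)(C)O[C@@H]1C(=O)C(C)=CC[C@H]1C(=C)CO[Si](c1ccccc1)(c1ccccc1)C(C)(C)C | intermediate (not isolated)
9 | (5S,6S)-5-(3-{[tert-butyl(diphenyl)silyl]oxy}prop-1-en-2-yl)-6-hydroxy-2-methylcyclohex-2-en-1-one | O[C@@H]1C(=O)C(C)=CC[C@H]1C(=C)CO[Si](c1ccccc1)(c1ccccc1)C(C)(C)C | intermediate
10 | di-tert-butyl dicarbonate | CC(C)(C)OC(=O)OC(=O)OC(C)(C)C | starting material
11 | tert-butyl (1S,6S)-6-(3-{[tert-butyl(diphenyl)silyl]oxy}prop-1-en-2-yl)-3-methyl-2-oxocyclohex-3-en-1-yl carbonate | CC(C)(C)OC(=O)O[C@@H]1C(=O)C(C)=CC[C@H]1C(=C)CO[Si](c1ccccc1)(c1ccccc1)C(C)(C)C | intermediate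
12 | (4S,4aR,8aS)-4-({[tert-butyl(diphenyl)silyl]oxy}methyl)-4-(iodomethyl)-7-methyl-4a,5-dihydro-4H-1,3-benzodioxine-2,8(8aH)-dione | O=C1O[C@@H]2C(=O)C(C)=CC[C@H]2[C@@](CI)(CO[Si](c3ccccc3)(c3ccccc3)C(C)(C)C)O1 | intermediate
13 | (5R,6S)-5-[(2R)-2-({[tert-butyl(diphenyl)silyl]oxy}methyl)oxiran-2-yl]-6-hydroxy-2-methylcyclohex-2-en-1-one | O[C@@H]1C(=O)C(C)=CC[C@H]1[C@]2(CO[Si](c3ccccc3)(c3ccccc3)C(C)(C)C)CO2 | intermediate
14 | 3-methylbutanoyl chloride | CC(C)CC(=O)Cl | starting material
15 | (1S,6R)-6-[(2R)-2-({[tert-butyl(diphenyl)silyl]oxy}methyl)oxiran-2-yl]-3-methyl-2-oxocyclohex-3-en-1-yl 3-methylbutanoate | CC(C)CC(=O)O[C@@H]1C(=O)C(C)=CC[C@H]1[C@]2(CO[Si](c3ccccc3)(c3ccccc3)C(C)(C)C)CO2 | intermediate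
16 | (1S,2S,6R)-6-[(2R)-2-({[tert-butyl(diphenyl)silyl]oxy}methyl)oxiran-2-yl]-2-hydroxy-3-methylcyclohex-3-en-1-yl 3-methylbutanoate | CC(C)CC(=O)O[C@@H]1[C@@H](O)C(C)=CC[C@H]1[C@]2(CO[Si](c3ccccc3)(c3ccccc3)C(C)(C)C)CO2 | intermediate
17 | (1R,2R,3S,4R,6S)-4-[(2R)-2-({[tert-butyl(diphenyl)silyl]oxy}methyl)oxiran-2-yl]-2-hydroxy-1-methyl-7-oxabicyclo[4.1.0]heptan-3-yl 3-methylbutanoate | CC(C)CC(=O)O[C@@H]1[C@@H](O)[C@@]2(C)O[C@H]2C[C@H]1[C@]3(CO[Si](c4ccccc4)(c4ccccc4)C(C)(C)C)CO3 | intermediate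
18 | (1R,2R,3S,4R,6S)-2-hydroxy-4-[(2S)-2-(hydroxymethyl)oxiran-2-yl]-1-methyl-7-oxabicyclo[4.1.0]heptan-3-yl 3-methylbutanoate | CC(C)CC(=O)O[C@@H]1[C@@H](O)[C@@]2(C)O[C@H]2C[C@H]1[C@]3(CO)CO3 | intermediate
19 | (1S,3S,4R,6S)-4-[(2R)-2-formyloxiran-2-yl]-1-methyl-2-oxo-7-oxabicyclo[4.1.0]heptan-3-yl 3-methylbutanoate | CC(C)CC(=O)O[C@@H]1C(=O)[C@@]2(C)O[C@H]2C[C@H]1[C@]3(C=O)CO3 | intermediate
20 | 2-allyl-4,4,5,5-tetramethyl-1,3,2-dioxaborolane | C=CCB1OC(C)(C)C(C)(C)O1 | starting material
21 | O-(pinacolatoboryl) derivative of 22 (C8–O–B(pin)) | CC(C)CC(=O)O[C@@H]1C(=O)[C@@]2(C)O[C@H]2C[C@H]1[C@]3(C(CC=C)OB4OC(C)(C)C(C)(C)O4)CO3 | intermediate (not isolated)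
22 | (1S,3S,4R,6S)-4-[(2R)-2-(1-hydroxybut-3-en-1-yl)oxiran-2-yl]-1-methyl-2-oxo-7-oxabicyclo[4.1.0]heptan-3-yl 3-methylbutanoate | CC(C)CC(=O)O[C@@H]1C(=O)[C@@]2(C)O[C@H]2C[C@H]1[C@]3(C(O)CC=C)CO3 | intermediate
23 | 2-methylbut-2-ene | CC=C(C)C | starting material
24 | (1S,3S,4R,6S)-4-[(2R)-2-(1-hydroxy-4-methylpent-3-en-1-yl)oxiran-2-yl]-1-methyl-2-oxo-7-oxabicyclo[4.1.0]heptan-3-yl 3-methylbutanoate | CC(C)CC(=O)O[C@@H]1C(=O)[C@@]2(C)O[C@H]2C[C@H]1[C@]3(C(O)CC=C(C)C)CO3 | intermediate
25 | (1S,3S,4R,6S)-1-methyl-4-[(2R)-2-(4-methylpent-3-enoyl)oxiran-2-yl]-2-oxo-7-oxabicyclo[4.1.0]heptan-3-yl 3-methylbutanoate | CC(C)CC(=O)O[C@@H]1C(=O)[C@@]2(C)O[C@H]2C[C@H]1[C@]3(C(=O)CC=C(C)C)CO3 | intermediate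
26 | (1S,3S,4R,6S)-4-{(2R)-2-[(2E)-4-hydroperoxy-4-methylpent-2-enoyl]oxiran-2-yl}-1-methyl-2-oxo-7-oxabicyclo[4.1.0]heptan-3-yl 3-methylbutanoate | CC(C)CC(=O)O[C@@H]1C(=O)[C@@]2(C)O[C@H]2C[C@H]1[C@]1(C(=O)/C=C/C(C)(C)OO)CO1 | target

**Totals and risks**

Total step count: 17. Longest linear sequence: 17 steps (fully linear from 1).

Steps most likely to fail:

1. Step 7. What may go wrong: oxygen delivery to the other face of the C7=C14 alkene (through the rotamer with the CH2–I+ terminus axial), or poor discrimination between the two faces, which would give the C7 epimer after step 8. Fallback: set C7 by reagent control instead of the tether. Setting out from 9, esterification with 14 (pyridine, DMAP, CH2Cl2) would give the isovalerate ester F1. Buffered fluoride (TBAF/AcOH, THF) would release the allylic alcohol F2. Sharpless asymmetric epoxidation [Ti(OiPr)4, L-(+)-diisopropyl tartrate, TBHP, 4 Å MS, CH2Cl2, −20 °C], which for 2-substituted allylic alcohols delivers oxygen in the (S)-2-alkylglycidol sense, would give the epoxy alcohol F3. Silylation with 5 (imidazole, DMF) comes back to the route at 15.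

2. Step 17. What may go wrong: hydrogen abstraction from a C11 methyl group instead of C9 (giving the regioisomeric secondary hydroperoxide), or drift of the C10=C11 bond into conjugation before photooxygenation. Fallback: bring in the peroxide as a protected building block and form C9=C10 by olefination. Setting out from 19, addition of dimethyl lithiomethylphosphonate (THF, −78 °C) would give the β-hydroxy phosphonate F4 and Dess–Martin oxidation the β-keto phosphonate F5. Separately, commercial 2-methylbut-3-en-2-ol would be perhydrolysed (50 % H2O2, cat. H2SO4) to 2-methylbut-3-en-2-yl hydroperoxide F6, capped with 2-methoxypropene (PPTS) as the peroxyketal F7, and ozonised (O3, CH2Cl2, −78 °C, then Me2S) to the peroxy aldehyde F8. Horner–Wadsworth–Emmons coupling of F5 with F8 (Ba(OH)2, wet THF) would give the (E)-enone peroxyketal F9, and aqueous acetic acid in THF would release the hydroperoxide, coming back to the route at 26.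

3. Step 12. What may go wrong: slow cleavage of the hindered silyl ether, and during long fluoride exposure migration of the isovaleryl group from O–C1 to the free O–C2, or alkoxide-triggered Payne-type migration of the oxirane between C14 and C8, which would scramble C7. Fallback: remove the neighbouring hydroxyl before silicon is touched and use acidic fluoride. Setting out from 17, Dess–Martin oxidation would give the epoxy ketone silyl ether F10, HF·pyridine in THF/pyridine would give the keto alcohol F11, and a second Dess–Martin oxidation comes back to the route at 19.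

Further compounds
F1 | step 7 | (1S,6S)-6-(3-{[tert-butyl(diphenyl)silyl]oxy}prop-1-en-2-yl)-3-methyl-2-oxocyclohex-3-en-1-yl 3-methylbutanoate | CC(C)CC(=O)O[C@@H]1C(=O)C(C)=CC[C@H]1C(=C)CO[Si](c1ccccc1)(c1ccccc1)C(C)(C)C
F2 | step 7 | (1S,6S)-6-(3-hydroxyprop-1-en-2-yl)-3-methyl-2-oxocyclohex-3-en-1-yl 3-methylbutanoate | CC(C)CC(=O)O[C@@H]1C(=O)C(C)=CC[C@H]1C(=C)CO
F3 | step 7 | (1S,6R)-6-[(2S)-2-(hydroxymethyl)oxiran-2-yl]-3-methyl-2-oxocyclohex-3-en-1-yl 3-methylbutanoate | CC(C)CC(=O)O[C@@H]1C(=O)C(C)=CC[C@H]1[C@]2(CO)CO2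
F4 | step 17 | dimethyl {2-hydroxy-2-[(2R)-2-[(1S,3S,4R,6S)-1-methyl-3-(3-methylbutanoyloxy)-2-oxo-7-oxabicyclo[4.1.0]heptan-4-yl]oxiran-2-yl]ethyl}phosphonate | CC(C)CC(=O)O[C@@H]1C(=O)[C@@]2(C)O[C@H]2C[C@H]1[C@]3(C(O)CP(=O)(OC)OC)CO3
F5 | step 17 | dimethyl {2-[(2R)-2-[(1S,3S,4R,6S)-1-methyl-3-(3-methylbutanoyloxy)-2-oxo-7-oxabicyclo[4.1.0]heptan-4-yl]oxiran-2-yl]-2-oxoethyl}phosphonate | CC(C)CC(=O)O[C@@H]1C(=O)[C@@]2(C)O[C@H]2C[C@H]1[C@]3(C(=O)CP(=O)(OC)OC)CO3
F6 | step 17 | 2-methylbut-3-en-2-yl hydroperoxide | C=CC(C)(C)OO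
F7 | step 17 | 3-[(2-methoxypropan-2-yl)peroxy]-3-methylbut-1-ene | C=CC(C)(C)OOC(C)(C)OC
F8 | step 17 | 2-[(2-methoxypropan-2-yl)peroxy]-2-methylpropanal | O=CC(C)(C)OOC(C)(C)OC
F9 | step 17 | 2-methoxypropan-2-yl peroxyketal of 26 | CC(C)CC(=O)O[C@@H]1C(=O)[C@@]2(C)O[C@H]2C[C@H]1[C@]3(C(=O)/C=C/C(C)(C)OOC(C)(C)OC)CO3
F10 | step 12 | (1S,3S,4R,6S)-4-[(2R)-2-({[tert-butyl(diphenyl)silyl]oxy}methyl)oxiran-2-yl]-1-methyl-2-oxo-7-oxabicyclo[4.1.0]heptan-3-yl 3-methylbutanoate | CC(C)CC(=O)O[C@@H]1C(=O)[C@@]2(C)O[C@H]2C[C@H]1[C@]3(CO[Si](c4ccccc4)(c4ccccc4)C(C)(C)C)CO3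
F11 | step 12 | (1S,3S,4R,6S)-4-[(2S)-2-(hydroxymethyl)oxiran-2-yl]-1-methyl-2-oxo-7-oxabicyclo[4.1.0]heptan-3-yl 3-methylbutanoate | CC(C)CC(=O)O[C@@H]1C(=O)[C@@]2(C)O[C@H]2C[C@H]1[C@]3(CO)CO3
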